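The reagent was the line I read first in these recipes.

in all of them: left-handed substrate 0.32 M; right-handed substrate 0.32 M; reagent 0.704 M (fed, over 6.0 h)
- north-east: free catalyst 24 mM; added ligand 83 mM; run made earlier; the fed solution adds 1.0 times the starting volume
- east: free catalyst 37 mM; added ligand 83 mM; run made earlier; the fed solution adds 1.0 times the starting volume
- south: free catalyst 17 mM; added ligand 120 mM; run made earlier; the fed solution adds 1.0 times the starting volume
- flask: free catalyst 17 mM; added ligand 83 mM; the fed solution adds 1.0 times the starting volume; time 15 h

I assumed that each substrate converted spends one reagent, so the reagent charged over the two substrates charged together is a ceiling on the fraction of the charge that can react. That fraction came to 110 % for this flask; I called it the reagent cover. But a cover above the whole charge says nothing of time, so I turned to the runs.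

| run | time / h | left-handed substrate / % | right-handed substrate / % |
|---|---|---|---|
| north-east | 0.667 | 45.0 | 45.5 |
| north-east | 1.33 | 39.4 | 40.7 |
| north-east | 2.00 | 34.5 | 35.3 |
| north-east | 3.00 | 27.5 | 27.6 |
| north-east | 5.00 | 15.6 | 16.3 |
| north-east | 10.0 | 4.6 | 4.5 |
| east | 1.50 | 38.0 | 37.6 |
| east | 3.00 | 25.9 | 25.9 |
| east | 5.00 | 12.8 | 13.6 |
| east | 6.00 | 8.4 | 8.2 |
| east | 8.00 | 3.4 | 3.7 |
| east | 10.0 | 2.4 | 2.6 |
| south | 2.00 | 36.7 | 37.3 |
| south | 4.00 | 25.1 | 25.0 |
| south | 5.00 | 20.0 | 20.8 |
| south | 8.00 | 10.7 | 11.1 |
| south | 10.0 | 8.6 | 9.3 |

(standard deviation of a reading: 0.3 percentage points)

The two substrates fell together: at 5.00 h the north-east run held 15.6 % and 16.3 %, with a scatter of 0.3 percentage points on each reading. So I did not take from these readings whether the catalyst was blind to handedness or the substrates turned into each other, and I left the excess in the product open.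

The flask's ratio of free catalyst to added ligand, 0.205, lay above south's and below north-east's. So I expected it to react faster than south and more slowly than north-east, and to stand below its cover at 15 h.

- part of the left-handed substrate and right-handed substrate charged together that has reacted at 15 h
- excess of left-handed product over right-handed product in the product at 15 h
- excess of right-handed substrate over left-handed substrate among what is left of the two at 15 h

- free catalyst is single-handed; left-handed substrate and right-handed substrate are mirror images of each other, charged as a racemate, each of them at the stated concentration
- every charge counts on the volume at the start, and the solution that is fed holds the whole dose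
- an excess is the difference of the two amounts in percent of their sum
- an excess is below zero if the other one leads

The forecast stood at 89.5 % reacted, 0.35 % in the product and 3 % in the substrate left, and said “resolution is only marginal”.

The flask gave 90.7 % reacted, 91.9 % in the product and 0.171 % in the substrate left.

    free catalyst + added ligand ⇌ idle complex (K = 34.0 L mol⁻¹, k = 0.00270 L mol⁻¹ s⁻¹)
    left-handed substrate ⇌ right-handed substrate (k = 0.00420 s⁻¹)
    reagent + free catalyst + right-handed substrate → free catalyst + right-handed product (k = 0.0200 L² mol⁻² s⁻¹)
    reagent + free catalyst + left-handed substrate → free catalyst + left-handed product (k = 0.480 L² mol⁻² s⁻¹)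
    reagent + free catalyst → spent catalyst (k = 1.30 × 10⁻⁴ L mol⁻¹ s⁻¹)
    2 reagent → self-condensation product (k = 1.50 × 10⁻⁴ L mol⁻¹ s⁻¹)

That conversion stood below the flask's cover of 110 %, with reagent at 5.5 % of its charge. In this flask the substrates stayed level while the left-handed product led, and the relaxation half-life of their interconversion by that step alone, 1.38 min with both ways counted, was short against 15 h. The neighbour flask charged with 0.18 M of reagent had a cover of 28.1 %. It reacted 27.8 %, with reagent down to 0.016 % of its charge, so there reagent was the limiting reagent. The excess of left-handed product in that neighbour flask stood at 92.0 %.

All runs are calculated for substances that don't exist, and the scatter is random.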